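| flask | substrate | partner | temperature | remark | time |
|---|---|---|---|---|---|
| Saturday's | 0.94 M | 0.47 M | 40 °C | run made earlier |  |
| grey | 0.47 M | 0.470 M | 40 °C |  | 30 min |
| teal | 0.47 M | 0.470 M | 60 °C |  | 30 min |
| amber | 0.47 M | 0.470 M | 20 °C |  | 30 min |

Saturday's run (percent of the substrate charged)

| time / min | double product / % |
|---|---|
| 1.50 | 1.6 |
| 3.00 | 4.3 |
| 5.00 | 6.1 |
| 6.00 | 6.1 |
| 8.00 | 7.6 |
| 10.0 | 8.5 |

(each reading ± 0.5 percentage points)

- double product is meant together with its crystals
- solid, in amounts per volume of the solution: crystals
- the numbers in the tables scatter with a standard deviation of 0.5 percentage points
- steps that have been proposed: substrate + partner -> mono adduct; partner + mono adduct <-> double product; crystals <-> double product; partner -> decomposition product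
- the earlier runs do not show what temperature does; that part of a forecast is a guess

- which flask leads in amount of double product, in percent of the substrate charged ("all alike" within 1.5 percentage points) (grey / teal / amber / all alike)
- how much double product is there at the end, in percent of the substrate charged: grey
- how much double product is there at the end, in percent of the substrate charged: teal
- how much double product is there at the end, in percent of the substrate charged: amber

The easy step is to read Saturday's column for a time: double product stood at half of its last reading at 3.00 min. Saturday's column holds no reading of the partner, and double product is a later product, so this is no measured half-life; as a rough clock we assume it is the time in which the first addition would halve the partner if the substrate stayed at Saturday's charge. So we define the count, rate constant of the first addition times substrate concentration times time; on that assumption 3.00 min at Saturday's substrate is worth 0.693 of a count, and Saturday's last reading stands at 2.31. Grey has half of that substrate but 30 min, which gives 3.47, a little further on than the readings reach. But temperature is a guess: taking a factor of 4 per step between these flasks, we reckon 0.866 for amber, below one, and 13.9 for teal, far past Saturday's count. With equal charges, and while the first addition goes on its own, the substrate left is one part in one plus the count, which is 53.6% for amber. So we expect amber to trail grey, and we leave teal open, since no reading stands at such a count.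

The forecast gave 29% for grey, 31% for teal and 16% for amber, with teal ahead: “Teal narrowly leads, but its margin over grey is uncertain.”

The flasks give 27.0% in grey, 1.64% in teal and 10.2% in amber, so grey leads.

    substrate + partner → mono adduct (k = 6.77 × 10⁻⁴ M⁻¹ s⁻¹, Ea = 68.0 kJ mol⁻¹)
    partner + mono adduct ⇌ double product (K = 3.70 M⁻¹, k = 0.00117 M⁻¹ s⁻¹, Ea = 76.0 kJ mol⁻¹, ΔH = −37.0 kJ mol⁻¹)
    crystals ⇌ double product, rate k3*(cs3 - [double product]) while solid is left; crystals form when [double product] > cs3 (solubility = 9.20 mM, k = 0.0251 s⁻¹)
    partner → decomposition product (k = 1.21 × 10⁻⁶ s⁻¹, Ea = 94.0 kJ mol⁻¹)
    (constants at 20 °C)

Teal ended with 87.3% of its substrate as mono adduct, its double product having stood at 9.73% after 15.0 min. Amber's remaining substrate, 65%, read through the same rule gives a count of 0.538 instead of our 0.866, so the cooling cost a factor near 6.44.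

The neighbour of amber charged with 0.12 M of partner has the same substrate, temperature and time, so it carries that count, and with substrate in excess its partner should fall to 58.4%. The flask shows 56% of its partner left, with 90% of the substrate still there.

All runs are simulated for substances that don't exist; noise was put on by code.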